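The ten-membered carbocycle is disconnected at C9–C10, the single bond that joins the 3(2H)-furanone ring (O, C10, C1, C2, C3) to the butenolide ring (C7, C8, O, C12, C11), which is carried as a furan. C9 is both alpha to the enolisable furanone carbon C10 and furfurylic to C8, so one base-mediated step turns a furfuryl chloride bearing a 2-methyl-3(2H)-furanone into the bridged macrocycle: the aromatic 3-oxidofuran is C-alkylated, which closes the ring, creates quaternary C10 and restores the furanone. The precursor is a 2,3,4-trisubstituted furan whose C7 carries the C6–C5–C4 chain ending in the furanone. Furan photooxygenation and dehydration then give the ylidene butenolide.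

Key step: step 22

Remark: germacrane locants are used (C1 furanone carbonyl, C2=C3 enol ether, C4 methyl-bearing methine, C5 methylene, C6 acyloxy carbon, C7/C11 butenolide beta/alpha carbons, C8 gamma carbon, C9 exocyclic methine, C10 quaternary carbon, C12 lactone carbonyl, C13 acetoxymethyl carbon); the target is read as (4S,6S,10S) with C7 and C10 cis across C8=C9 (E), and C10 stays epimerisable until step 22, so its configuration before that step is immaterial.

Step 1
Reactants: 1 furan-3,4-diyldimethanol
Product: 2 [4-(tert-butyldiphenylsilyloxymethyl)furan-3-yl]methanol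
Conditions: TBDPSCl (1.0 equiv), imidazole, DMF, 0 °C; 1 used in excess (2.5 equiv) and recovered
Reagents that add atoms: tert-butyl(chloro)diphenylsilane (TBDPSCl), CC(C)(C)[Si](Cl)(c1ccccc1)c1ccccc1
Why: Statistical monosilylation of a symmetrical diol (silyl ether formation), in which excess diol and a bulky silyl chloride should favour the monoether.

Step 2
Reactants: 2 [4-(tert-butyldiphenylsilyloxymethyl)furan-3-yl]methanol
Product: 3 4-(tert-butyldiphenylsilyloxymethyl)furan-3-carbaldehyde
Conditions: MnO2 (activated, 15 equiv), CH2Cl2, rt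
Reagents that add atoms: none
Why: Benzylic-type oxidation of a furyl carbinol with MnO2, which should stop at the aldehyde and leave the silyl ether untouched.

Step 3
Reactants: 3 4-(tert-butyldiphenylsilyloxymethyl)furan-3-carbaldehyde
Product: 7 4-(tert-butyldiphenylsilyloxymethyl)-2-(hydroxymethyl)furan-3-carbaldehyde, via lithium amino alkoxide 4 (not isolated), via C2-lithiated amino alkoxide 5 (not isolated), via hydroxymethylated amino alkoxide 6 (not isolated)
Conditions: Me2NCH2CH2N(Me)Li (from Me2NCH2CH2NHMe and n-BuLi), THF, −78 °C; n-BuLi, −78 → −20 °C; (CH2O)n, −78 °C → rt; H2O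
Reagents that add atoms: formaldehyde (from paraformaldehyde), C=O
Why: Alpha-amino alkoxide-directed ortho-lithiation, in which the lithium amide masks the aldehyde as 4, the chelating dimethylamino arm should steer n-BuLi to C2 (the furan alpha position next to the directing group) to give 5, formaldehyde traps the aryllithium as 6, and aqueous work-up returns the aldehyde.

Step 4
Reactants: 7 4-(tert-butyldiphenylsilyloxymethyl)-2-(hydroxymethyl)furan-3-carbaldehyde
Product: 8 4-(tert-butyldiphenylsilyloxymethyl)-2-(triethylsilyloxymethyl)furan-3-carbaldehyde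
Conditions: TESCl, imidazole, CH2Cl2, 0 °C
Reagents that add atoms: chlorotriethylsilane (TESCl), CC[Si](Cl)(CC)CC
Why: Standard silylation of the primary alcohol, with the labile triethylsilyl group chosen so that it can later be removed beside the two tert-butyl-substituted silyl ethers.

Step 5
Reactants: 9 methyl (S)-3-hydroxy-2-methylpropanoate
Product: 10 methyl (S)-3-(tert-butyldimethylsilyloxy)-2-methylpropanoate
Conditions: TBSCl, imidazole, CH2Cl2, rt
Reagents that add atoms: tert-butyl(chloro)dimethylsilane (TBSCl), CC(C)(C)[Si](C)(C)Cl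
Why: Standard silyl ether formation on the primary alcohol, which does not involve the stereocentre that becomes C4.

Step 6
Reactants: 10 methyl (S)-3-(tert-butyldimethylsilyloxy)-2-methylpropanoate
Product: 12 (S)-3-(tert-butyldimethylsilyloxy)-2-methylpropanal, via aluminium hemiacetal 11 (not isolated)
Conditions: i-Bu2AlH (1.1 equiv), CH2Cl2, −78 °C; MeOH, then aq. potassium sodium tartrate
Reagents that add atoms: none
Why: Partial ester reduction with i-Bu2AlH, in which the tetrahedral adduct 11 persists at −78 °C and releases the aldehyde only on work-up, so over-reduction and epimerisation of the alpha centre should be avoided.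

Step 7
Reactants: 12 (S)-3-(tert-butyldimethylsilyloxy)-2-methylpropanal
Product: 13 (R)-tert-butyl(4,4-dibromo-2-methylbut-3-enyloxy)dimethylsilane
Conditions: CBr4, PPh3, 2,6-lutidine, CH2Cl2, 0 °C
Reagents that add atoms: tetrabromomethane, BrC(Br)(Br)Br
Why: Corey–Fuchs dibromoolefination (Wittig-type reaction of Ph3P=CBr2) under buffered, non-enolising conditions, so the alpha stereocentre should survive, unlike under basic diazophosphonate homologation.

Step 8
Reactants: 13 (R)-tert-butyl(4,4-dibromo-2-methylbut-3-enyloxy)dimethylsilane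
Product: 15 (R)-tert-butyldimethyl[2-methyl-4-(trimethylsilyl)but-3-ynyloxy]silane, via lithium acetylide 14 (not isolated)
Conditions: n-BuLi (2.1 equiv), THF, −78 °C; TMSCl, −78 °C → rt
Reagents that add atoms: chlorotrimethylsilane (TMSCl), C[Si](C)(C)Cl
Why: Second stage of the Corey–Fuchs alkyne synthesis, in which n-BuLi converts the dibromoalkene into acetylide 14 (bromine–lithium exchange, 1,2-shift, deprotonation) and TMSCl caps the alkyne in the same flask for the later organolithium step.

Step 9
Reactants: 15 (R)-tert-butyldimethyl[2-methyl-4-(trimethylsilyl)but-3-ynyloxy]silane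
Product: 16 (R)-2-methyl-4-(trimethylsilyl)but-3-yn-1-ol
Conditions: camphorsulfonic acid (cat.), MeOH/CH2Cl2, 0 °C
Reagents that add atoms: none
Why: Acid-catalysed methanolysis cleaves the primary silyl ether, whereas the alkynyl C–Si bond is stable to mild acid and is lost only with base or fluoride.

Step 10
Reactants: 16 (R)-2-methyl-4-(trimethylsilyl)but-3-yn-1-ol
Product: 17 (R)-(4-iodo-3-methylbut-1-ynyl)trimethylsilane
Conditions: I2, PPh3, imidazole, CH2Cl2, 0 °C → rt
Reagents that add atoms: iodine, II
Why: Appel-type iodination of a primary alcohol, an SN2 displacement at the CH2 group that leaves the adjacent stereocentre untouched.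

Step 11
Reactants: 17 (R)-(4-iodo-3-methylbut-1-ynyl)trimethylsilane and 8 4-(tert-butyldiphenylsilyloxymethyl)-2-(triethylsilyloxymethyl)furan-3-carbaldehyde
Product: 19 (3S)-1-[4-(tert-butyldiphenylsilyloxymethyl)-2-(triethylsilyloxymethyl)furan-3-yl]-3-methyl-5-(trimethylsilyl)pent-4-yn-1-ol (both C6 epimers), via alkyllithium 18 (not isolated)
Conditions: 17 (1.3 equiv), t-BuLi (2.6 equiv), Et2O, −78 °C; 8, −78 °C; H2O
Reagents that add atoms: none
Why: Iodine–lithium exchange gives the primary alkyllithium 18 (the silyl cap prevents alkyne deprotonation), whose 1,2-addition to the aldehyde forms the C5–C6 bond; C6 is formed unselectively and is corrected in steps 12 and 13.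

Step 12
Reactants: 19 furyl carbinol (C6 epimers)
Product: 20 (3S)-1-[4-(tert-butyldiphenylsilyloxymethyl)-2-(triethylsilyloxymethyl)furan-3-yl]-3-methyl-5-(trimethylsilyl)pent-4-yn-1-one
Conditions: Dess–Martin periodinane, pyridine, CH2Cl2, 0 °C → rt
Reagents that add atoms: none
Why: Dess–Martin oxidation of the secondary furyl carbinol under pyridine buffering, which is compatible with the silyl ethers and the alkynylsilane and cannot epimerise C4 (beta to the new ketone).

Step 13
Reactants: 20 furyl ketone
Product: 21 (1S,3S)-1-[4-(tert-butyldiphenylsilyloxymethyl)-2-(triethylsilyloxymethyl)furan-3-yl]-3-methyl-5-(trimethylsilyl)pent-4-yn-1-ol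
Conditions: (R)-2-methyl-CBS-oxazaborolidine (0.5 equiv), BH3·SMe2, THF, −30 °C; MeOH
Reagents that add atoms: none
Why: Corey–Bakshi–Shibata reduction, in which the (R)-oxazaborolidine should treat the disubstituted furyl group as the large and the C5 methylene as the small substituent and deliver hydride to the Re face, setting C6 as S under reagent control.

Step 14
Reactants: 21 (4S,6S) furyl carbinol
Product: 22 tert-butyldimethylsilyl ether of 21 ((4S,6S) silyl ether)
Conditions: TBSOTf, 2,6-lutidine, CH2Cl2, −78 → 0 °C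
Reagents that add atoms: tert-butyldimethylsilyl trifluoromethanesulfonate (TBSOTf), CC(C)(C)[Si](C)(C)OS(=O)(=O)C(F)(F)F
Why: Silylation of a hindered secondary alcohol with a silyl triflate and a hindered base, which does not affect C6.

Step 15
Reactants: 22 (4S,6S) silyl ether
Product: 23 terminal alkyne (22 without the alkynyl trimethylsilyl group)
Conditions: K2CO3 (0.3 equiv), MeOH/THF, 0 °C
Reagents that add atoms: none
Why: Base-catalysed protodesilylation of the alkynylsilane in methanol, which should be much faster than methanolysis of the triethylsilyl ethers at 0 °C.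

Step 16
Reactants: 24 ethyl (S)-lactate
Product: 25 (S)-2-hydroxy-N-methoxy-N-methylpropanamide
Conditions: MeNHOMe·HCl, i-PrMgCl, THF, −20 → 0 °C; aq. NH4Cl
Reagents that add atoms: N,O-dimethylhydroxylamine hydrochloride, CNOC.Cl
Why: Weinreb amide synthesis by aminolysis of the ester with the chloromagnesium amide of N,O-dimethylhydroxylamine, which tolerates the free hydroxyl as its magnesium alkoxide.

Step 17
Reactants: 25 (S)-2-hydroxy-N-methoxy-N-methylpropanamide
Product: 26 (S)-N-methoxy-N-methyl-2-(triethylsilyloxy)propanamide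
Conditions: TESCl, imidazole, CH2Cl2, 0 °C → rt
Reagents that add atoms: chlorotriethylsilane (TESCl), CC[Si](Cl)(CC)CC
Why: Standard silylation of the secondary alcohol, using the same labile silyl group as on the C9 oxygen so that both are removed together in step 19.

Step 18
Reactants: 23 terminal alkyne and 26 (S)-N-methoxy-N-methyl-2-(triethylsilyloxy)propanamide
Product: 29 (2S,6S,8S)-8-(tert-butyldimethylsilyloxy)-8-[4-(tert-butyldiphenylsilyloxymethyl)-2-(triethylsilyloxymethyl)furan-3-yl]-6-methyl-2-(triethylsilyloxy)oct-4-yn-3-one, via lithium acetylide 27 (not isolated), via tetrahedral lithium adduct 28 (not isolated)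
Conditions: 23, n-BuLi (1.0 equiv), THF, −78 °C; 26, −78 → −20 °C; AcOH, −78 °C
Reagents that add atoms: none
Why: Weinreb ketone synthesis, in which acetylide 27 adds once to the amide to give the chelated adduct 28 and the cold acidic quench releases the ynone while protonating the liberated amine so that it cannot add to the triple bond; this forms the C1–C2 bond.

Step 19
Reactants: 29 alpha'-triethylsilyloxy ynone
Product: 30 (2S,6S,8S)-8-(tert-butyldimethylsilyloxy)-8-[4-(tert-butyldiphenylsilyloxymethyl)-2-(hydroxymethyl)furan-3-yl]-2-hydroxy-6-methyloct-4-yn-3-one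
Conditions: HF·pyridine, pyridine, THF, 0 °C
Reagents that add atoms: none
Why: Graded silyl ether lability, in which buffered HF·pyridine should cleave the two triethylsilyl ethers well before the tert-butyl-substituted ones and, being non-nucleophilic, cannot solvolyse the furfuryl position.

Step 20
Reactants: 30 dihydroxy ynone
Product: 32 5-{(2S,4S)-4-(tert-butyldimethylsilyloxy)-4-[4-(tert-butyldiphenylsilyloxymethyl)-2-(hydroxymethyl)furan-3-yl]butan-2-yl}-2-methylfuran-3(2H)-one (C10 epimers), via diethylamino enone 31 (not isolated)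
Conditions: Et2NH, EtOH, rt; then AcOH/H2O/THF, rt
Reagents that add atoms: none
Why: Net 5-endo oxa-Michael cyclisation of an alpha'-hydroxy ynone, in which diethylamine adds to the ynone faster than base can isomerise it (protecting C4) to give 31 and acid-promoted addition–elimination by the hydroxyl closes the 3(2H)-furanone ring; the enolisable C10 may be a mixture.

Step 21
Reactants: 32 furanone furfuryl alcohol
Product: 34 furanone furfuryl chloride (32 with CH2Cl in place of CH2OH), via furfuryl mesylate 33 (not isolated)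
Conditions: MsCl, 2,4,6-collidine, LiCl, DMF, 0 °C; cold work-up, used at once
Reagents that add atoms: lithium chloride, [Li+].[Cl-]
Why: Mesylation of the primary furfuryl alcohol and in situ SN2 exchange of mesylate 33 by chloride should give the chloride without ionisation, and collidine is too weak a base to enolise the furanone.

Step 22
Reactants: 34 furanone furfuryl chloride
Product: 36 (4S,6S,10S) furan-fused macrocycle with the 3(2H)-furanone bridge (C6 OTBS and C13 OTBDPS), via caesium 3-oxidofuran 35 (not isolated)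
Conditions: Cs2CO3 (3 equiv), MeCN, 45 °C, 34 added over 12 h by syringe pump (final 0.001 M)
Reagents that add atoms: none
Why: Proposed new method: Cs2CO3 removes the acidic C10–H of the 2-methyl-3(2H)-furanone to give the aromatic 3-oxidofuran 35, whose enolate carbon C10 displaces chloride from the furfurylic C9 by SN2, and the product is quaternary at C10 and cannot re-enolise there, so the new centre cannot epimerise. The closest known reaction types are the intermolecular C2-alkylation of 2-monosubstituted 3(2H)-furanone enolates with benzylic or allylic halides and the closure of ten-membered carbocycles by alkylation of stabilised carbanions with allylic halides; their union in a dearomatising macrocyclisation is untested. The ten-membered carbocycle C1–C10 closes in a 10-exo-tet mode, which completes the oxygen-bridged 11-oxabicyclo[6.2.1] core. C10 is the only new stereocentre and is set by the face of the planar oxidofuran that C9 reaches: the C4 centre on C3 should keep its hydrogen, not its methyl, inside the forming ring next to the furanone oxygen, which sends C5 and hence C9 to one face and leaves the C10 methyl on the other, syn to the C4 methyl, with the outward-pointing C6 silyloxy group as a second bias. The step needs C- over O-alkylation, C10 over C2, cyclisation over oligomerisation and retention of C4: C10 lies in the pi face over which the short tether arches, whereas the oxido oxygen would have to be reached in the ring plane through an eleven-membered ether and C2 through an eight-membered ring at a carbon without enolate character; slow addition at high dilution suppresses dimers, and carbonate is too weak to remove the gamma C4–H. Two flat five-membered rings and only three freely rotating sp3 atoms (C4, C5, C6) in the tether keep the entropic and transannular cost low.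

Step 23
Reactants: 36 bis-silylated macrocycle
Product: 37 (4S,6S,10S) macrocyclic diol (C6 OH and C13 OH)
Conditions: n-Bu4NF, AcOH (1:1), THF, 0 → 40 °C
Reagents that add atoms: none
Why: Fluoride-mediated cleavage of both silyl ethers, with acetic acid buffering so that the furanone and its C4 centre are not exposed to a basic medium.

Step 24
Reactants: 37 macrocyclic diol
Product: 38 C13 monoacetate (C6 OH free)
Conditions: AcCl (1.1 equiv), 2,4,6-collidine, CH2Cl2, −78 °C
Reagents that add atoms: acetyl chloride, CC(Cl)=O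
Why: Chemoselective acylation of the primary alcohol at low temperature, since the secondary C6 alcohol flanked by the furan and the ring should react far more slowly.

Step 25
Reactants: 38 C13 monoacetate and 39 3-methylbut-2-enoyl chloride
Product: 40 macrocyclic furan with C13 acetate and C6 3-methylbut-2-enoate
Conditions: 39, pyridine, DMAP (cat.), CH2Cl2, 0 °C → rt
Reagents that add atoms: none
Why: DMAP-catalysed acylation of the secondary alcohol, run without trialkylamine so that vinylketene formation and deconjugation of the senecioyl group are avoided.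

Step 26
Reactants: 40 macrocyclic furan diester
Product: 42 C8-hydroxy butenolide (either C8 epimer), via furan endoperoxide 41 (not isolated)
Conditions: O2, hν (visible), tetraphenylporphyrin (cat.), CH2Cl2, −78 °C; then i-Pr2NEt, −78 °C → rt
Reagents that add atoms: dioxygen (as singlet oxygen), O=O
Why: Singlet-oxygen [4+2] cycloaddition across C8 and C12 of the furan gives 41, and Kornblum–DeLaMare fragmentation removes the only bridgehead hydrogen (C12–H), so C12 becomes the lactone carbonyl and C8 a hemiketal whose configuration is erased in step 27; the electron-poor alkenes should not compete with the furan.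

Step 27
Reactants: 42 C8-hydroxy butenolide
Product: 43 CNP0102620.1 (target)
Conditions: camphorsulfonic acid (cat.), 4 Å molecular sieves, toluene, 50 °C
Reagents that add atoms: none
Why: Acid-catalysed E1-type dehydration of the gamma-hydroxybutenolide toward C9, the only neighbouring carbon bearing hydrogen, under reversible conditions that should give the less strained C8=C9 isomer with C7 and C10 cis, as the ten-membered ring requires.

Compound list
1 | furan-3,4-diyldimethanol | OCc1cocc1CO | starting material
2 | [4-(tert-butyldiphenylsilyloxymethyl)furan-3-yl]methanol | OCc1cocc1CO[Si](c1ccccc1)(c1ccccc1)C(C)(C)C | intermediate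
3 | 4-(tert-butyldiphenylsilyloxymethyl)furan-3-carbaldehyde | O=Cc1cocc1CO[Si](c1ccccc1)(c1ccccc1)C(C)(C)C | intermediate
4 | lithium alpha-amino alkoxide from 3 and lithium [2-(dimethylamino)ethyl](methyl)amide (formed in the flask) | [Li]OC(N(C)CCN(C)C)c1cocc1CO[Si](c1ccccc1)(c1ccccc1)C(C)(C)C | intermediate
5 | C2-lithiated alpha-amino alkoxide (formed in the flask) | [Li]OC(N(C)CCN(C)C)c1c([Li])occ1CO[Si](c1ccccc1)(c1ccccc1)C(C)(C)C | intermediate
6 | hydroxymethylated alpha-amino alkoxide, dilithium salt (formed in the flask) | [Li]OCc1occ(CO[Si](c2ccccc2)(c2ccccc2)C(C)(C)C)c1C(O[Li])N(C)CCN(C)C | intermediate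
7 | 4-(tert-butyldiphenylsilyloxymethyl)-2-(hydroxymethyl)furan-3-carbaldehyde | O=Cc1c(CO)occ1CO[Si](c1ccccc1)(c1ccccc1)C(C)(C)C | intermediate
8 | 4-(tert-butyldiphenylsilyloxymethyl)-2-(triethylsilyloxymethyl)furan-3-carbaldehyde | O=Cc1c(CO[Si](CC)(CC)CC)occ1CO[Si](c1ccccc1)(c1ccccc1)C(C)(C)C | intermediate
9 | methyl (S)-3-hydroxy-2-methylpropanoate | COC(=O)[C@@H](C)CO | starting material
10 | methyl (S)-3-(tert-butyldimethylsilyloxy)-2-methylpropanoate | COC(=O)[C@@H](C)CO[Si](C)(C)C(C)(C)C | intermediate
11 | diisobutylaluminium hemiacetal of 10 (formed in the flask) | COC(O[Al](CC(C)C)CC(C)C)[C@@H](C)CO[Si](C)(C)C(C)(C)C | intermediate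
12 | (S)-3-(tert-butyldimethylsilyloxy)-2-methylpropanal | O=C[C@@H](C)CO[Si](C)(C)C(C)(C)C | intermediate
13 | (R)-tert-butyl(4,4-dibromo-2-methylbut-3-enyloxy)dimethylsilane | BrC(Br)=C[C@@H](C)CO[Si](C)(C)C(C)(C)C | intermediate
14 | lithium (R)-4-(tert-butyldimethylsilyloxy)-3-methylbut-1-ynide (formed in the flask) | [Li]C#C[C@@H](C)CO[Si](C)(C)C(C)(C)C | intermediate
15 | (R)-tert-butyldimethyl[2-methyl-4-(trimethylsilyl)but-3-ynyloxy]silane | C[Si](C)(C)C#C[C@@H](C)CO[Si](C)(C)C(C)(C)C | intermediate
16 | (R)-2-methyl-4-(trimethylsilyl)but-3-yn-1-ol | C[Si](C)(C)C#C[C@@H](C)CO | intermediate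
17 | (R)-(4-iodo-3-methylbut-1-ynyl)trimethylsilane | C[Si](C)(C)C#C[C@@H](C)CI | intermediate
18 | [(S)-2-methyl-4-(trimethylsilyl)but-3-ynyl]lithium (formed in the flask) | C[Si](C)(C)C#C[C@@H](C)C[Li] | intermediate
19 | (3S)-1-[4-(tert-butyldiphenylsilyloxymethyl)-2-(triethylsilyloxymethyl)furan-3-yl]-3-methyl-5-(trimethylsilyl)pent-4-yn-1-ol, both epimers at C6 | C[Si](C)(C)C#C[C@@H](C)CC(O)c1c(CO[Si](CC)(CC)CC)occ1CO[Si](c1ccccc1)(c1ccccc1)C(C)(C)C | intermediate
20 | (3S)-1-[4-(tert-butyldiphenylsilyloxymethyl)-2-(triethylsilyloxymethyl)furan-3-yl]-3-methyl-5-(trimethylsilyl)pent-4-yn-1-one | C[Si](C)(C)C#C[C@@H](C)CC(=O)c1c(CO[Si](CC)(CC)CC)occ1CO[Si](c1ccccc1)(c1ccccc1)C(C)(C)C | intermediate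
21 | (1S,3S)-1-[4-(tert-butyldiphenylsilyloxymethyl)-2-(triethylsilyloxymethyl)furan-3-yl]-3-methyl-5-(trimethylsilyl)pent-4-yn-1-ol | C[Si](C)(C)C#C[C@@H](C)C[C@H](O)c1c(CO[Si](CC)(CC)CC)occ1CO[Si](c1ccccc1)(c1ccccc1)C(C)(C)C | intermediate
22 | tert-butyldimethylsilyl ether of 21, (4S,6S) | C[Si](C)(C)C#C[C@@H](C)C[C@H](O[Si](C)(C)C(C)(C)C)c1c(CO[Si](CC)(CC)CC)occ1CO[Si](c1ccccc1)(c1ccccc1)C(C)(C)C | intermediate
23 | terminal alkyne, (4S,6S): 22 without the alkynyl trimethylsilyl group | C#C[C@@H](C)C[C@H](O[Si](C)(C)C(C)(C)C)c1c(CO[Si](CC)(CC)CC)occ1CO[Si](c1ccccc1)(c1ccccc1)C(C)(C)C | intermediate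
24 | ethyl (S)-lactate | C[C@H](O)C(=O)OCC | starting material
25 | (S)-2-hydroxy-N-methoxy-N-methylpropanamide | C[C@H](O)C(=O)N(C)OC | intermediate
26 | (S)-N-methoxy-N-methyl-2-(triethylsilyloxy)propanamide | C[C@H](O[Si](CC)(CC)CC)C(=O)N(C)OC | intermediate
27 | lithium acetylide of 23 (formed in the flask) | [Li]C#C[C@@H](C)C[C@H](O[Si](C)(C)C(C)(C)C)c1c(CO[Si](CC)(CC)CC)occ1CO[Si](c1ccccc1)(c1ccccc1)C(C)(C)C | intermediate
28 | tetrahedral lithium adduct of 27 and 26 (formed in the flask) | C[C@H](O[Si](CC)(CC)CC)C(O[Li])(N(C)OC)C#C[C@@H](C)C[C@H](O[Si](C)(C)C(C)(C)C)c1c(CO[Si](CC)(CC)CC)occ1CO[Si](c1ccccc1)(c1ccccc1)C(C)(C)C | intermediate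
29 | (2S,6S,8S)-8-(tert-butyldimethylsilyloxy)-8-[4-(tert-butyldiphenylsilyloxymethyl)-2-(triethylsilyloxymethyl)furan-3-yl]-6-methyl-2-(triethylsilyloxy)oct-4-yn-3-one | C[C@H](O[Si](CC)(CC)CC)C(=O)C#C[C@@H](C)C[C@H](O[Si](C)(C)C(C)(C)C)c1c(CO[Si](CC)(CC)CC)occ1CO[Si](c1ccccc1)(c1ccccc1)C(C)(C)C | intermediate
30 | (2S,6S,8S)-8-(tert-butyldimethylsilyloxy)-8-[4-(tert-butyldiphenylsilyloxymethyl)-2-(hydroxymethyl)furan-3-yl]-2-hydroxy-6-methyloct-4-yn-3-one | C[C@H](O)C(=O)C#C[C@@H](C)C[C@H](O[Si](C)(C)C(C)(C)C)c1c(CO)occ1CO[Si](c1ccccc1)(c1ccccc1)C(C)(C)C | intermediate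
31 | beta-(diethylamino) enone from 30 and diethylamine (formed in the flask) | C[C@H](O)C(=O)C=C(N(CC)CC)[C@@H](C)C[C@H](O[Si](C)(C)C(C)(C)C)c1c(CO)occ1CO[Si](c1ccccc1)(c1ccccc1)C(C)(C)C | intermediate
32 | 5-{(2S,4S)-4-(tert-butyldimethylsilyloxy)-4-[4-(tert-butyldiphenylsilyloxymethyl)-2-(hydroxymethyl)furan-3-yl]butan-2-yl}-2-methylfuran-3(2H)-one, both epimers at C10 | CC1OC(=CC1=O)[C@@H](C)C[C@H](O[Si](C)(C)C(C)(C)C)c1c(CO)occ1CO[Si](c1ccccc1)(c1ccccc1)C(C)(C)C | intermediate
33 | furfuryl methanesulfonate of 32 (formed in the flask) | CC1OC(=CC1=O)[C@@H](C)C[C@H](O[Si](C)(C)C(C)(C)C)c1c(COS(C)(=O)=O)occ1CO[Si](c1ccccc1)(c1ccccc1)C(C)(C)C | intermediate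
34 | furanone furfuryl chloride: 32 with chloromethyl in place of hydroxymethyl | CC1OC(=CC1=O)[C@@H](C)C[C@H](O[Si](C)(C)C(C)(C)C)c1c(CCl)occ1CO[Si](c1ccccc1)(c1ccccc1)C(C)(C)C | intermediate
35 | caesium 2-methylfuran-3-olate (3-oxidofuran) of 34 (formed in the flask) | [Cs+].Cc1oc(cc1[O-])[C@@H](C)C[C@H](O[Si](C)(C)C(C)(C)C)c1c(CCl)occ1CO[Si](c1ccccc1)(c1ccccc1)C(C)(C)C | intermediate
36 | (4S,6S,10S) macrocycle: ten-membered carbocycle C1–C10 with C1 ketone, C2=C3 and the C3–O–C10 bridge, furan fused at C7/C8 (oxygen between C8 and C12), C6 OTBS, C13 OTBDPS | CC(C)(C)[Si](c1ccccc1)(c1ccccc1)OCc1c2c(C[C@]3(C)OC(=CC3=O)[C@@H](C)C[C@@H]2O[Si](C)(C)C(C)(C)C)oc1 | intermediate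
37 | (4S,6S,10S) macrocyclic diol: 36 with free C6 and C13 hydroxyls | OCc1c2c(C[C@]3(C)OC(=CC3=O)[C@@H](C)C[C@@H]2O)oc1 | intermediate
38 | (4S,6S,10S) C13 monoacetate with free C6 hydroxyl | CC(=O)OCc1c2c(C[C@]3(C)OC(=CC3=O)[C@@H](C)C[C@@H]2O)oc1 | intermediate
39 | 3-methylbut-2-enoyl chloride (senecioyl chloride) | CC(C)=CC(=O)Cl | starting material
40 | (4S,6S,10S) macrocyclic furan with C13 acetate and C6 3-methylbut-2-enoate | CC(=O)OCc1c2c(C[C@]3(C)OC(=CC3=O)[C@@H](C)C[C@@H]2OC(=O)C=C(C)C)oc1 | intermediate
41 | furan endoperoxide of 40: O–O bridge between C8 and C12 (formed in the flask) | CC(=O)OCC1=C2C3(C[C@]4(C)OC(=CC4=O)[C@@H](C)C[C@@H]2OC(=O)C=C(C)C)OOC1O3 | intermediate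
42 | (4S,6S,10S) C8-hydroxy butenolide (12,8-lactone, C7=C11), either C8 epimer | CC(=O)OCC1=C2C(O)(C[C@]3(C)OC(=CC3=O)[C@@H](C)C[C@@H]2OC(=O)C=C(C)C)OC1=O | intermediate
43 | CNP0102620.1: (4S,6S,10S,8E)-13-acetoxy-6-(3-methylbut-2-enoyloxy)-1-oxo-3,10-epoxygermacra-2,7(11),8-trien-12,8-olide | CC(=O)OCC1=C2/C(=C\[C@]3(C)OC(=CC3=O)[C@@H](C)C[C@@H]2OC(=O)C=C(C)C)OC1=O | target

Total step count: 27. Longest linear sequence: 21 steps (from 9 to 43: steps 5–15 and 18–27).

Steps most likely to fail

Step 22 (key step, new method). What may go wrong: C9 may reach the wrong face of the oxidofuran (poor facial selectivity at C10), intermolecular alkylation may outrun ring closure, or the furfuryl chloride may solvolyse before it cyclises. Fallback with known chemistry, setting out from compound 22 and returning at compound 36: C10 is fixed by auxiliary-controlled alkylation and the ring is closed by a Nozaki–Hiyama–Kishi reaction.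
- Selective methanolysis of the primary triethylsilyl ether of 22 (pyridinium p-toluenesulfonate, MeOH, 0 °C) should give the furfuryl alcohol F1, and Appel bromination (CBr4, PPh3, −20 °C) the furfuryl bromide F2.
- (2R,5R)-2-tert-butyl-5-methyl-1,3-dioxolan-4-one F3, made from (R)-lactic acid and pivalaldehyde under acid catalysis with azeotropic removal of water, is deprotonated with LiN(i-Pr)2 at −78 °C to its lithium enolate F4.
- F4 should be alkylated by F2 anti to the tert-butyl group (self-regeneration of stereocentres) to give the (2R,5S)-dioxolanone F5, in which C10 is already quaternary and correctly configured.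
- LiAlH4 opens F5 to the (10S) diol F6, and NIS with catalytic AgNO3 (dark, 0 °C) converts the alkynylsilane into the iodoalkyne F7.
- Dess–Martin oxidation of the primary alcohol gives the alpha-hydroxy aldehyde F8, and CrCl2 with catalytic NiCl2 in THF/DMF at high dilution should close the ten-membered ring between C1 and C2 to the macrocyclic propargylic diol F9.
- MnO2 oxidises F9 to the macrocyclic alpha'-hydroxy ynone F10, and Et2NH followed by AcOH effects the 5-endo oxa-Michael closure of the furanone to give 36.

Step 13. What may go wrong: the di-ortho-substituted furyl group is twisted out of conjugation and may not act as the large substituent, so hydride delivery may discriminate the ketone faces poorly. Fallback, setting out from compound 19 (no oxidation needed) and returning at compounds 21 and 23: the C6 epimers of 19 are separated by chromatography into 21 and the (4S,6R) alcohol F11. Mitsunobu inversion of F11 (4-nitrobenzoic acid, PPh3, diisopropyl azodicarboxylate) should give the (4S,6S) 4-nitrobenzoate F12. Methanolysis (K2CO3, MeOH) removes the ester and the alkynyl silyl group together to give the (4S,6S) alkynol F13, and silylation (TBSOTf, 2,6-lutidine) rejoins the route at 23.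

Step 3. What may go wrong: lithiation may occur at C5 next to the silyloxymethyl group instead of C2, the silyl group may migrate from oxygen to the lithiated carbon, or the hydroxymethylation may be incomplete. Fallback, setting out from compound 2 and returning at compound 8: the lithium alkoxide of the C3 hydroxymethyl group serves as the directing group. n-BuLi (2.2 equiv, THF, 0 °C) should give the C2-lithiated lithium alkoxide F14 (alkoxide-directed ortho-lithiation), and paraformaldehyde then gives the diol F15. TESCl (1.0 equiv, imidazole, −78 °C) should silylate the less hindered C2 hydroxymethyl group, the other being flanked by two substituents, to give the mono-triethylsilyl ether F16, and MnO2 oxidation of the remaining furyl carbinol gives 8.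

Further compounds
F1 | step 22 | furfuryl alcohol: 22 with the C9 triethylsilyl ether cleaved | C[Si](C)(C)C#C[C@@H](C)C[C@H](O[Si](C)(C)C(C)(C)C)c1c(CO)occ1CO[Si](c1ccccc1)(c1ccccc1)C(C)(C)C
F2 | step 22 | furfuryl bromide from F1 | C[Si](C)(C)C#C[C@@H](C)C[C@H](O[Si](C)(C)C(C)(C)C)c1c(CBr)occ1CO[Si](c1ccccc1)(c1ccccc1)C(C)(C)C
F3 | step 22 | (2R,5R)-2-tert-butyl-5-methyl-1,3-dioxolan-4-one | C[C@H]1O[C@@H](C(C)(C)C)OC1=O
F4 | step 22 | lithium enolate of F3 | [Li]OC1=C(C)O[C@@H](C(C)(C)C)O1
F5 | step 22 | (2R,5S)-2-tert-butyl-5-methyl-5-(furfuryl)-1,3-dioxolan-4-one from F4 and F2 | C[Si](C)(C)C#C[C@@H](C)C[C@H](O[Si](C)(C)C(C)(C)C)c1c(C[C@]2(C)O[C@@H](C(C)(C)C)OC2=O)occ1CO[Si](c1ccccc1)(c1ccccc1)C(C)(C)C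
F6 | step 22 | (10S) diol with C1 primary and C10 tertiary hydroxyls | C[Si](C)(C)C#C[C@@H](C)C[C@H](O[Si](C)(C)C(C)(C)C)c1c(C[C@](C)(O)CO)occ1CO[Si](c1ccccc1)(c1ccccc1)C(C)(C)C
F7 | step 22 | iodoalkyne diol | IC#C[C@@H](C)C[C@H](O[Si](C)(C)C(C)(C)C)c1c(C[C@](C)(O)CO)occ1CO[Si](c1ccccc1)(c1ccccc1)C(C)(C)C
F8 | step 22 | iodoalkyne alpha-hydroxy aldehyde | IC#C[C@@H](C)C[C@H](O[Si](C)(C)C(C)(C)C)c1c(C[C@](C)(O)C=O)occ1CO[Si](c1ccccc1)(c1ccccc1)C(C)(C)C
F9 | step 22 | macrocyclic propargylic diol (C1 OH mixture, C10 OH, C2–C3 alkyne) | CC(C)(C)[Si](c1ccccc1)(c1ccccc1)OCc1c2c(C[C@](C)(O)C(O)C#C[C@@H](C)C[C@@H]2O[Si](C)(C)C(C)(C)C)oc1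
F10 | step 22 | macrocyclic alpha'-hydroxy ynone | CC(C)(C)[Si](c1ccccc1)(c1ccccc1)OCc1c2c(C[C@](C)(O)C(=O)C#C[C@@H](C)C[C@@H]2O[Si](C)(C)C(C)(C)C)oc1
F11 | step 13 | (4S,6R) alcohol, C6 epimer of 21 | C[Si](C)(C)C#C[C@@H](C)C[C@@H](O)c1c(CO[Si](CC)(CC)CC)occ1CO[Si](c1ccccc1)(c1ccccc1)C(C)(C)C
F12 | step 13 | (4S,6S) 4-nitrobenzoate | C[Si](C)(C)C#C[C@@H](C)C[C@H](OC(=O)c1ccc(cc1)[N+](=O)[O-])c1c(CO[Si](CC)(CC)CC)occ1CO[Si](c1ccccc1)(c1ccccc1)C(C)(C)C
F13 | step 13 | (4S,6S) alkynol with terminal alkyne | C#C[C@@H](C)C[C@H](O)c1c(CO[Si](CC)(CC)CC)occ1CO[Si](c1ccccc1)(c1ccccc1)C(C)(C)C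
F14 | step 3 | C2-lithiated lithium alkoxide of 2 | [Li]OCc1c([Li])occ1CO[Si](c1ccccc1)(c1ccccc1)C(C)(C)C
F15 | step 3 | [4-(tert-butyldiphenylsilyloxymethyl)furan-2,3-diyl]dimethanol | OCc1occ(CO[Si](c2ccccc2)(c2ccccc2)C(C)(C)C)c1CO
F16 | step 3 | [4-(tert-butyldiphenylsilyloxymethyl)-2-(triethylsilyloxymethyl)furan-3-yl]methanol | OCc1c(CO[Si](CC)(CC)CC)occ1CO[Si](c1ccccc1)(c1ccccc1)C(C)(C)C
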